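**Assumption:** the (S)-configured biaryl bisphosphine is taken to deliver the (2S)-flavanone, by analogy with the facial selectivity seen for cyclic enones; if the measured sense is opposite, use the (R)-ligand. The target SMILES corresponds to (2S)-7,4'-dihydroxy-8,3'-diprenylflavanone.

## Retrosynthetic overview

1. Disconnect C2–C1' last: Rh-catalysed enantioselective 1,4-addition of the B-ring boronic acid **14** to chromone **10** sets the only stereocentre (2S).
2. Chromone **10** (rings A and C) comes from one C5 linchpin, penta-1,4-diyn-3-one **9**. One alkyne builds ring A by Diels–Alder/Alder–Rickert benzannulation with a dimedone-derived bis-silyloxy diene **5**; the other alkyne closes ring C by 6-endo oxa-Michael in the same pot.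
3. Diene **5** already carries the 8-prenyl group and both ring-A oxygens (from dimedone + prenyl bromide).
4. Ring B is bought as 4-bromophenol, then ortho-C-prenylated and borylated.
5. Ring order: A (benzannulation), then C immediately in the same operation; B is attached last.

## Route

**Step 1**
Reactants: **1** dimedone (5,5-dimethylcyclohexane-1,3-dione); **2** prenyl bromide
Product: **3** 5,5-dimethyl-2-(3-methylbut-2-en-1-yl)cyclohexane-1,3-dione
Conditions: KOH (1.05 equiv), H2O/acetone, **2** (1.0 equiv), rt → 50 °C
Reagents that add atoms: prenyl bromide, CC(C)=CCBr (reactant **2**)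
Why: C-alkylation of a cyclic 1,3-dione enolate with a reactive allylic halide in protic medium, which favours C- over O-alkylation; no stereocentre.

**Step 2**
Reactants: **3**; **4** chlorotrimethylsilane
Product: **5** 5,5-dimethyl-2-(3-methylbut-2-en-1-yl)-1,3-bis(trimethylsilyloxy)cyclohexa-1,3-diene
Conditions: LDA (2.3 equiv), THF, −78 → 0 °C; TMSCl (2.6 equiv), −78 °C → rt; non-aqueous work-up (pentane, filter), use crude
Reagents that add atoms: TMSCl, C[Si](C)(C)Cl
Why: 1,3-dione dianion formation (enol O–H, then the γ-CH2, equivalent on both sides by symmetry) followed by double O-silylation gives the cross-conjugated bis(silyl enol ether) diene; no stereocentre.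

**Step 3**
Reactants: **6** ethyl formate; **7** ethynylmagnesium bromide
Product: **8** penta-1,4-diyn-3-ol
Conditions: **7** (2.2 equiv), THF, 0 °C → rt; aq NH4Cl
Reagents that add atoms: ethyl formate, CCOC=O; ethynylmagnesium bromide, C#C[Mg]Br (both reactants)
Why: double Grignard addition to a formate ester gives the symmetrical secondary bis-propargylic alcohol; the carbinol carbon bears two identical groups, so no stereocentre.

**Step 4**
Reactants: **8**
Product: **9** penta-1,4-diyn-3-one (used as a dried, filtered solution; not concentrated to dryness)
Conditions: activated MnO2 (10 equiv), CH2Cl2, 0 °C → rt; filter through Celite/Na2SO4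
Reagents that add atoms: none
Why: MnO2 oxidation of an activated (bis-propargylic) alcohol to the ketone under neutral conditions that leave the terminal alkynes untouched.

**Step 5 (key step: rings A and C formed in one pot)**
Reactants: **5**; **9** (2.5 equiv)
Product: **10** 7-hydroxy-8-(3-methylbut-2-en-1-yl)-4H-chromen-4-one
Conditions: CH2Cl2, 0 °C → rt; evaporate; toluene, 130 °C, sealed tube (− isobutene); cool; Et2NH (3 equiv), MeOH, rt; then AcOH, 40 °C
Reagents that add atoms: none (all product atoms come from **5** and **9**; the TMS groups and isobutene are lost)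
Why: Proposed new method: the unsubstituted diene terminus (C4) of **5** attacks the terminal alkyne carbon of one ynone arm in a Diels–Alder reaction to give a bicyclo[2.2.2]octadiene, which on heating expels isobutene (Alder–Rickert retro-Diels–Alder) to give 1-[2,4-bis(trimethylsilyloxy)-3-prenylphenyl]prop-2-yn-1-one with the acyl group ortho/para to the two oxygens and prenyl between them; amine/MeOH then removes both TMS groups, converts the remaining ynone arm into an enaminone, and the ortho-phenol closes 6-endo with loss of Et2NH to give the chromone; the closest known reactions are the bis-silyloxy-cyclohexadiene/alkynyl-carbonyl Diels–Alder/Alder–Rickert synthesis of resorcinols and the amine-mediated cyclisation of o-hydroxyaryl ynones to chromones; no stereocentre is formed.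

**Step 6**
Reactants: **11** 4-bromophenol; **2** prenyl bromide
Product: **12** 4-bromo-2-(3-methylbut-2-en-1-yl)phenol
Conditions: NaH (1.0 equiv), toluene, 0 °C → rt; **2** (1.0 equiv)
Reagents that add atoms: prenyl bromide, CC(C)=CCBr (reactant **2**)
Why: ortho-C-alkylation of a tight-ion-pair sodium phenoxide in a non-polar solvent; the para position is blocked by Br, so only ortho-prenylation (plus separable O-prenyl ether) is possible.

**Step 7**
Reactants: **12**; **13** tetrahydroxydiboron
Product: **14** [4-hydroxy-3-(3-methylbut-2-en-1-yl)phenyl]boronic acid
Conditions: XPhos Pd G2 (1 mol %), XPhos (2 mol %), KOAc (3 equiv), EtOH, 80 °C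
Reagents that add atoms: tetrahydroxydiboron, OB(O)B(O)O
Why: Pd(0)-catalysed Miyaura-type borylation of the aryl bromide with B2(OH)4 gives the boronic acid directly and tolerates the free phenol and the trisubstituted alkene.

**Step 8**
Reactants: **10**; **14** (3 equiv)
Product: **15** glabrol, (2S)-7-hydroxy-2-[4-hydroxy-3-(3-methylbut-2-en-1-yl)phenyl]-8-(3-methylbut-2-en-1-yl)chroman-4-one
Conditions: [Rh(OH)(cod)]2 (2.5 mol %), (S)-MeO-F12-BIPHEP [(S)-6,6'-dimethoxy-2,2'-bis{bis(3,4,5-trifluorophenyl)phosphino}biphenyl] (6 mol %), toluene/H2O 10:1, 40 °C, no added base; neutral work-up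
Reagents that add atoms: none beyond reactant **14** (the C3 hydrogen comes from water)
Why: Hayashi–Miyaura Rh(I)-catalysed asymmetric conjugate arylation of the chromone enone, where the chiral bisphosphine–Rh–aryl species adds to one enantioface of C2=C3 to set C2 as (S), and the base-free medium keeps both phenols protonated and prevents retro-oxa-Michael racemisation.

## Compound list

1 | dimedone (5,5-dimethylcyclohexane-1,3-dione) | CC1(C)CC(=O)CC(=O)C1 | starting material
2 | prenyl bromide (1-bromo-3-methylbut-2-ene) | CC(C)=CCBr | starting material
3 | 5,5-dimethyl-2-(3-methylbut-2-en-1-yl)cyclohexane-1,3-dione | CC(C)=CCC1C(=O)CC(C)(C)CC1=O | intermediate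
4 | chlorotrimethylsilane | C[Si](C)(C)Cl | starting material (reagent)
5 | 5,5-dimethyl-2-(3-methylbut-2-en-1-yl)-1,3-bis(trimethylsilyloxy)cyclohexa-1,3-diene | CC(C)=CCC1=C(O[Si](C)(C)C)CC(C)(C)C=C1O[Si](C)(C)C | intermediate
6 | ethyl formate | CCOC=O | starting material
7 | ethynylmagnesium bromide | C#C[Mg]Br | starting material
8 | penta-1,4-diyn-3-ol | C#CC(O)C#C | intermediate
9 | penta-1,4-diyn-3-one | C#CC(=O)C#C | intermediate
10 | 7-hydroxy-8-(3-methylbut-2-en-1-yl)-4H-chromen-4-one | O=c1ccoc2c(CC=C(C)C)c(O)ccc12 | intermediate
11 | 4-bromophenol | Oc1ccc(Br)cc1 | starting material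
12 | 4-bromo-2-(3-methylbut-2-en-1-yl)phenol | CC(C)=CCc1cc(Br)ccc1O | intermediate
13 | tetrahydroxydiboron | OB(O)B(O)O | starting material (reagent)
14 | [4-hydroxy-3-(3-methylbut-2-en-1-yl)phenyl]boronic acid | CC(C)=CCc1cc(B(O)O)ccc1O | intermediate
15 | glabrol, (2S) | CC(C)=CCc1cc([C@@H]2CC(=O)c3ccc(O)c(CC=C(C)C)c3O2)ccc1O | target

## Summary

Total steps: 8. Longest linear sequence: 4 (steps 1 → 2 → 5 → 8, or 3 → 4 → 5 → 8).

Three steps most likely to fail:

- **Step 5.** Risks are bis-cycloaddition or polymerisation of the sensitive diynone, and Mukaiyama–Michael addition in place of cycloaddition. Fallback: replace **9** with the stable mono-alkyne 5,5-dimethoxypent-1-yn-3-one (from the Weinreb amide of 3,3-dimethoxypropanoic acid and ethynylmagnesium bromide). The same benzannulation then gives an o-hydroxyaryl β-keto acetal, and ring C is closed by mild acid (acetal exchange and loss of MeOH) rather than by oxa-Michael onto a second alkyne.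
- **Step 8.** Risks are low reactivity of the unprotected 7-hydroxychromone, protodeboronation of the electron-rich boronic acid, and uncertain level or sense of induction. Fallback: run the arylation on bis-TBS-protected partners (7-OTBS chromone and O-TBS boronic acid, each by TBSCl/imidazole) and finish with buffered HF·pyridine. This costs three extra steps but removes the acidic phenols from the catalytic step.
- **Step 2.** Risks are incomplete dianion formation and hydrolysis of the bis-silyl diene. Fallback: switch to an acyclic diene, 1-methoxy-2-prenyl-1,3-bis(trimethylsilyloxy)buta-1,3-diene, made from methyl 2-prenylacetoacetate by stepwise Et3N/TMSCl then LDA/TMSCl. Its ynone cycloadduct aromatises by loss of MeOSiMe3 instead of isobutene, giving the same 2,4-dioxygenated 3-prenylaryl ketone.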